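Ring A carries oxygen on C1 and C3, 4-hydroxybenzyl groups on C2, C4 and C6 and the ethano chain on C5. This is the pattern of a 3,5,7-triketo acid, benzylated on all three methylenes, after aldol folding. Everything rests on cutting the C6–C5 bond of ring A. The precursor is a 3,5-dibenzylated 2-pyrone whose C6 bears a benzylated 2-oxoalkyl chain ending in ring B. Its C4 oxygen already holds the methyl group, so ring A is born unsymmetrical. In one operation hydroxide opens the lactone, the old pyrone C3 bonds to the side-chain ketone carbon, and loss of water and CO2 aromatises ring A. Hydrogenolysis of five benzyl ethers finishes bleochrin B.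

Key step: step 11

Remark (numbering): ring A is C1 (OMe), C2 (benzyl), C3 (OH), C4 (benzyl), C5 (ethano chain), C6 (benzyl). "Chain C1–C9" counts the opened pyrone from its carboxyl carbon, so chain C2 = pyrone C3 = ring A C6, and chain C7 = side-chain ketone = ring A C5.
Remark (stereochemistry): the carbon between pyrone C6 and the side-chain ketone is enolisable. The key-step precursor is therefore a racemate that cannot be kept as one enantiomer, and it is drawn without a descriptor. The target has no stereocentre.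
Remark (design): a free hydroxyl on pyrone C4 would lead through the same closure to the mirror-symmetric resorcinol and force a statistical methylation. Putting the methyl group on that oxygen beforehand changes no skeletal atom and no bond formed. The hydroxy series is kept as a fallback.

Step 1
Reactants: 1 methyl 3-(4-hydroxyphenyl)propanoate
Product: 2 methyl 3-[4-(benzyloxy)phenyl]propanoate
Conditions: BnBr, K2CO3, acetone, reflux
Reagents that add atoms: benzyl bromide, BrCc1ccccc1
Why: Williamson ether synthesis, in which the phenoxide made by K2CO3 displaces bromide in an SN2 reaction and the methyl ester is untouched.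

Step 2
Reactants: 2 methyl 3-[4-(benzyloxy)phenyl]propanoate (two molecules)
Product: 3 methyl 2-[4-(benzyloxy)benzyl]-5-[4-(benzyloxy)phenyl]-3-oxopentanoate (racemic)
Conditions: NaH, MeOH (cat.), THF, reflux; then 1 M HCl
Reagents that add atoms: none
Why: Claisen self-condensation, in which the ester enolate acylates a second ester molecule and deprotonation of the remaining C2–H of the β-keto ester pulls the equilibrium over; the new centre is enolisable and of no consequence.

Step 3
Reactants: 3 methyl 2-[4-(benzyloxy)benzyl]-5-[4-(benzyloxy)phenyl]-3-oxopentanoate, 2 methyl 3-[4-(benzyloxy)phenyl]propanoate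
Product: 4 methyl 2,4-bis[4-(benzyloxy)benzyl]-7-[4-(benzyloxy)phenyl]-3,5-dioxoheptanoate (mixture of diastereomers and enol forms)
Conditions: 3 (2 equiv), LiN(iPr)2 (4.2 equiv), THF, −78 to 0 °C; then 2 (1 equiv), −78 to 0 °C; then 1 M HCl; surplus 3 recovered
Reagents that add atoms: none
Why: γ-Acylation of a β-keto ester dianion (Claisen type), in which the more basic C4 carbanion attacks ester 2 and the second equivalent of the cheap dianion takes up the acidic proton of the product; both centres are enolisable and vanish in step 4.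

Step 4
Reactants: 4 methyl 2,4-bis[4-(benzyloxy)benzyl]-7-[4-(benzyloxy)phenyl]-3,5-dioxoheptanoate
Product: 5 3,5-bis[4-(benzyloxy)benzyl]-6-{2-[4-(benzyloxy)phenyl]ethyl}-4-hydroxy-2H-pyran-2-one
Conditions: DBU, toluene, reflux; then 1 M HCl wash
Reagents that add atoms: none
Why: Base-mediated lactonisation of a 3,5-diketo ester, in which the C5 enolate oxygen attacks the ester carbonyl (6-exo-trig), methanol leaves and the stabilised pyronate is the thermodynamic sink.

Step 5
Reactants: 5 3,5-bis[4-(benzyloxy)benzyl]-6-{2-[4-(benzyloxy)phenyl]ethyl}-4-hydroxy-2H-pyran-2-one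
Product: 6 3,5-bis[4-(benzyloxy)benzyl]-6-{2-[4-(benzyloxy)phenyl]ethyl}-4-methoxy-2H-pyran-2-one
Conditions: Me2SO4, K2CO3, acetone, reflux
Reagents that add atoms: dimethyl sulfate, COS(=O)(=O)OC
Why: O-Alkylation of the ambident pyronate with a hard methylating agent under carbonate/acetone conditions, the standard way to 4-methoxy-2-pyrones rather than 2-methoxy-4-pyrones, the pyrone hydroxyl being the only acidic site.

Step 6
Reactants: 7 2-bromo-5-hydroxybenzaldehyde
Product: 8 5-(benzyloxy)-2-bromobenzaldehyde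
Conditions: BnBr, K2CO3, DMF, 25 °C
Reagents that add atoms: benzyl bromide, BrCc1ccccc1
Why: Williamson ether synthesis on the phenol, with aldehyde and aryl bromide inert to carbonate.

Step 7
Reactants: 8 5-(benzyloxy)-2-bromobenzaldehyde, 9 diethyl {2-[methoxy(methyl)amino]-2-oxoethyl}phosphonate
Product: 10 (E)-3-[5-(benzyloxy)-2-bromophenyl]-N-methoxy-N-methylprop-2-enamide
Conditions: NaH, THF, 0 to 25 °C
Reagents that add atoms: none
Why: Horner–Wadsworth–Emmons olefination with a stabilised phosphonate anion, which gives the E-alkene and installs the two chain carbons and the acyl-transfer group at once; the geometry is erased in step 9.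

Step 8
Reactants: 10 (E)-3-[5-(benzyloxy)-2-bromophenyl]-N-methoxy-N-methylprop-2-enamide, 11 4-(benzyloxy)benzyl chloride
Product: 13 (E)-3-{5-(benzyloxy)-2-[4-(benzyloxy)benzyl]phenyl}-N-methoxy-N-methylprop-2-enamide, via [4-(benzyloxy)benzyl]zinc chloride 12 (not isolated)
Conditions: 11, Zn dust, LiCl, THF, 25 °C; then 10, Pd(OAc)2 (2 mol %), SPhos (4 mol %), THF, 25 to 40 °C
Reagents that add atoms: zinc, [Zn] (present only in 12)
Why: Negishi coupling, in which zinc inserts into the benzylic C–Cl bond, zerovalent palladium formed from Pd(OAc)2 and SPhos adds oxidatively to the crowded electron-rich aryl bromide, and transmetalation with reductive elimination forms the diarylmethane bond, the enamide being inert to an organozinc.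

Step 9
Reactants: 13 (E)-3-{5-(benzyloxy)-2-[4-(benzyloxy)benzyl]phenyl}-N-methoxy-N-methylprop-2-enamide
Product: 14 3-{5-(benzyloxy)-2-[4-(benzyloxy)benzyl]phenyl}-N-methoxy-N-methylpropanamide
Conditions: H2 (4 atm), RhCl(PPh3)3 (5 mol %), toluene/EtOH, 50 °C
Reagents that add atoms: none
Why: Homogeneous hydrogenation, in which RhCl(PPh3)3 saturates the 1,2-disubstituted alkene but has no pathway for hydrogenolysis of aryl benzyl ethers or of the N–O bond.

Step 10
Reactants: 6 3,5-bis[4-(benzyloxy)benzyl]-6-{2-[4-(benzyloxy)phenyl]ethyl}-4-methoxy-2H-pyran-2-one, 14 3-{5-(benzyloxy)-2-[4-(benzyloxy)benzyl]phenyl}-N-methoxy-N-methylpropanamide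
Product: 15 3,5-bis[4-(benzyloxy)benzyl]-6-(1-[4-(benzyloxy)phenyl]-5-{5-(benzyloxy)-2-[4-(benzyloxy)benzyl]phenyl}-3-oxopentan-2-yl)-4-methoxy-2H-pyran-2-one (racemic)
Conditions: 6, LiN(iPr)2 (1.1 equiv), THF, −78 °C; then 14, −78 to −20 °C; then aq. NH4Cl
Reagents that add atoms: none
Why: Weinreb ketone synthesis with a lithiated 6-alkyl-4-methoxy-2-pyrone (a vinylogous ester enolate), in which only the CH2 on C6 is vinylogously activated, C3 and C5 are blocked so the exocyclic carbon reacts, and the chelated tetrahedral adduct lasts until the quench and so prevents over-addition and proton transfer from the acidic product; the new centre is enolisable and racemic.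

Step 11
Reactants: 15 3,5-bis[4-(benzyloxy)benzyl]-6-(1-[4-(benzyloxy)phenyl]-5-{5-(benzyloxy)-2-[4-(benzyloxy)benzyl]phenyl}-3-oxopentan-2-yl)-4-methoxy-2H-pyran-2-one
Product: 18 2,4,6-tris[4-(benzyloxy)benzyl]-3-(2-{5-(benzyloxy)-2-[4-(benzyloxy)benzyl]phenyl}ethyl)-5-methoxyphenol, via seco acid 16 (not isolated), via cyclic aldol 17 (not isolated)
Conditions: KOH (2 M aq.), 1,4-dioxane, 70 °C, under argon; then 2 M HCl to pH 2, 50 °C
Reagents that add atoms: water (as hydroxide), O (its oxygen is held only by 16 and 17 and leaves again with CO2)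
Why: Hydroxide adds to the lactone carbonyl and opens 15 to the carboxylate of seco acid 16, a 3-methoxy-5,7-dioxo-2-enoate whose deprotonation at chain C4 gives a dienolate with chain C2 (the old pyrone C3) as its far, nucleophilic end. This carbon attacks the chain C7 ketone in a 6-(enolendo)-exo-trig aldol, which forms the C6–C5 bond and closes ring A as the cyclic aldol 17. E1cB loss of water gives a cyclohexa-2,5-dienone with the carboxylate on its sp3 carbon, and this expels CO2 because a phenoxide results, so the reversible aldol is drained by aromatisation and the acid only completes the process and protonates 18. The closest known reaction type is the alkali-induced refolding of 4-oxygenated 2-pyrones that bear a 2-oxoalkyl group on C6 into orsellinic acids and orcinols, the chemical counterpart of stilbene-synthase folding. No stereocentre has to be controlled, since the three transient centres of 17 and the labile centre of 15 all end as sp2 carbons. The step needs aldol folding of chain C2 onto C7 only, and the substrate secures it because the carboxylate cannot act as acyl donor and Claisen closure at the benzylated chain C6 would stop at a quaternary carbon, while the enol ether masks the chain C3 carbonyl and thereby shuts off the reverse fold (chain C8 onto C3), cleavage at C3 and early decarboxylation, and fixes the methyl ether on C1 alone.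

Step 12
Reactants: 18 2,4,6-tris[4-(benzyloxy)benzyl]-3-(2-{5-(benzyloxy)-2-[4-(benzyloxy)benzyl]phenyl}ethyl)-5-methoxyphenol
Product: 19 bleochrin B
Conditions: H2 (1 atm), Pd/C (10 wt %), THF/MeOH, 25 °C
Reagents that add atoms: none
Why: Catalytic hydrogenolysis, which cleaves the five O–CH2Ph bonds while the aryl methyl ether and the diarylmethane and bibenzyl C–C bonds are inert.

Compound list
1 | methyl 3-(4-hydroxyphenyl)propanoate | COC(=O)CCc1ccc(O)cc1 | starting material
2 | methyl 3-[4-(benzyloxy)phenyl]propanoate | COC(=O)CCc1ccc(OCc2ccccc2)cc1 | intermediate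
3 | methyl 2-[4-(benzyloxy)benzyl]-5-[4-(benzyloxy)phenyl]-3-oxopentanoate (racemic, enolisable centre) | COC(=O)C(Cc1ccc(OCc2ccccc2)cc1)C(=O)CCc1ccc(OCc2ccccc2)cc1 | intermediate
4 | methyl 2,4-bis[4-(benzyloxy)benzyl]-7-[4-(benzyloxy)phenyl]-3,5-dioxoheptanoate (diastereomer and enol mixture) | COC(=O)C(Cc1ccc(OCc2ccccc2)cc1)C(=O)C(Cc1ccc(OCc2ccccc2)cc1)C(=O)CCc1ccc(OCc2ccccc2)cc1 | intermediate
5 | 3,5-bis[4-(benzyloxy)benzyl]-6-{2-[4-(benzyloxy)phenyl]ethyl}-4-hydroxy-2H-pyran-2-one | O=C1OC(CCc2ccc(OCc3ccccc3)cc2)=C(Cc2ccc(OCc3ccccc3)cc2)C(O)=C1Cc1ccc(OCc2ccccc2)cc1 | intermediate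
6 | 3,5-bis[4-(benzyloxy)benzyl]-6-{2-[4-(benzyloxy)phenyl]ethyl}-4-methoxy-2H-pyran-2-one | COC1=C(Cc2ccc(OCc3ccccc3)cc2)C(=O)OC(CCc2ccc(OCc3ccccc3)cc2)=C1Cc1ccc(OCc2ccccc2)cc1 | intermediate
7 | 2-bromo-5-hydroxybenzaldehyde | O=Cc1cc(O)ccc1Br | starting material
8 | 5-(benzyloxy)-2-bromobenzaldehyde | O=Cc1cc(OCc2ccccc2)ccc1Br | intermediate
9 | diethyl {2-[methoxy(methyl)amino]-2-oxoethyl}phosphonate | CCOP(=O)(CC(=O)N(C)OC)OCC | starting material
10 | (E)-3-[5-(benzyloxy)-2-bromophenyl]-N-methoxy-N-methylprop-2-enamide | CON(C)C(=O)/C=C/c1cc(OCc2ccccc2)ccc1Br | intermediate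
11 | 4-(benzyloxy)benzyl chloride | ClCc1ccc(OCc2ccccc2)cc1 | starting material
12 | [4-(benzyloxy)benzyl]zinc chloride (not isolated) | Cl[Zn]Cc1ccc(OCc2ccccc2)cc1 | intermediate
13 | (E)-3-{5-(benzyloxy)-2-[4-(benzyloxy)benzyl]phenyl}-N-methoxy-N-methylprop-2-enamide | CON(C)C(=O)/C=C/c1cc(OCc2ccccc2)ccc1Cc1ccc(OCc2ccccc2)cc1 | intermediate
14 | 3-{5-(benzyloxy)-2-[4-(benzyloxy)benzyl]phenyl}-N-methoxy-N-methylpropanamide | CON(C)C(=O)CCc1cc(OCc2ccccc2)ccc1Cc1ccc(OCc2ccccc2)cc1 | intermediate
15 | 3,5-bis[4-(benzyloxy)benzyl]-6-(1-[4-(benzyloxy)phenyl]-5-{5-(benzyloxy)-2-[4-(benzyloxy)benzyl]phenyl}-3-oxopentan-2-yl)-4-methoxy-2H-pyran-2-one (racemic, labile centre) | COC1=C(Cc2ccc(OCc3ccccc3)cc2)C(=O)OC(C(Cc2ccc(OCc3ccccc3)cc2)C(=O)CCc2cc(OCc3ccccc3)ccc2Cc2ccc(OCc3ccccc3)cc2)=C1Cc1ccc(OCc2ccccc2)cc1 | intermediate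
16 | (E)-2,4,6-tris[4-(benzyloxy)benzyl]-9-{5-(benzyloxy)-2-[4-(benzyloxy)benzyl]phenyl}-3-methoxy-5,7-dioxonon-2-enoic acid (alkene geometry as released from the ring, sp3 centres unassigned, not isolated) | OC(=O)/C(Cc1ccc(OCc2ccccc2)cc1)=C(OC)\C(Cc1ccc(OCc2ccccc2)cc1)C(=O)C(Cc1ccc(OCc2ccccc2)cc1)C(=O)CCc1cc(OCc2ccccc2)ccc1Cc1ccc(OCc2ccccc2)cc1 | intermediate
17 | 1,3,5-tris[4-(benzyloxy)benzyl]-6-(2-{5-(benzyloxy)-2-[4-(benzyloxy)benzyl]phenyl}ethyl)-6-hydroxy-2-methoxy-4-oxocyclohex-2-ene-1-carboxylic acid (diastereomer mixture, all centres lost on aromatisation, not isolated) | OC(=O)C1(Cc2ccc(OCc3ccccc3)cc2)C(OC)=C(Cc2ccc(OCc3ccccc3)cc2)C(=O)C(Cc2ccc(OCc3ccccc3)cc2)C1(O)CCc1cc(OCc2ccccc2)ccc1Cc1ccc(OCc2ccccc2)cc1 | intermediate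
18 | 2,4,6-tris[4-(benzyloxy)benzyl]-3-(2-{5-(benzyloxy)-2-[4-(benzyloxy)benzyl]phenyl}ethyl)-5-methoxyphenol | COc1c(Cc2ccc(OCc3ccccc3)cc2)c(O)c(Cc2ccc(OCc3ccccc3)cc2)c(CCc2cc(OCc3ccccc3)ccc2Cc2ccc(OCc3ccccc3)cc2)c1Cc1ccc(OCc2ccccc2)cc1 | intermediate
19 | bleochrin B (no stereocentre) | COc1c(Cc2ccc(O)cc2)c(O)c(Cc2ccc(O)cc2)c(CCc2cc(O)ccc2Cc2ccc(O)cc2)c1Cc1ccc(O)cc1 | target

Total step count: 12.
Longest linear sequence: 8 (steps 1, 2, 3, 4, 5, 10, 11, 12).

Steps most likely to fail

**Step 11 (key step).** Bond formation between chain C2 and chain C7, both fully substituted, may be slower than retro-Claisen cleavage of the 5,7-diketone by hydroxide. The opened acid may also merely relactonise on acidification, and displacement of methoxide from pyrone C4 is a further leak.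

The fallback sets out from 5 and 14 and comes back at 18. The ring is closed in the free hydroxy series, where the nucleophile is a true β-keto carboxylate carbanion rather than the far end of a dienolate, and the methyl group is added afterwards.
- The dianion of 5 (LiN(iPr)2, 2.2 equiv, THF, −78 to 0 °C) is acylated by 14. This gives racemic 3,5-bis[4-(benzyloxy)benzyl]-6-(1-[4-(benzyloxy)phenyl]-5-{5-(benzyloxy)-2-[4-(benzyloxy)benzyl]phenyl}-3-oxopentan-2-yl)-4-hydroxy-2H-pyran-2-one F1.
- KOH in aqueous dioxane followed by HCl should convert it, by opening, aldol closure, dehydration and decarboxylation, into the mirror-symmetric 2,4,6-tris[4-(benzyloxy)benzyl]-5-(2-{5-(benzyloxy)-2-[4-(benzyloxy)benzyl]phenyl}ethyl)benzene-1,3-diol F2.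
- MeI (1 equiv) and K2CO3 in acetone methylate one of the two equivalent hydroxyls. Recovered diol is recycled and the route is rejoined at 18.
- Any material demethylated in step 11 itself enters this path at the diol stage.

**Step 10.** The delocalised, secondary and crowded carbanion of 6 may add too slowly to the amide carbonyl, so that proton exchange with the α-CH2 of 14 simply returns both partners.

The fallback sets out from 14 and 6 and comes back at 15. Acylation is replaced by aldol addition and oxidation.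
- iBu2AlH (THF, −78 °C) reduces 14 to 3-{5-(benzyloxy)-2-[4-(benzyloxy)benzyl]phenyl}propanal F3.
- Lithiated 6 adds to this far more electrophilic carbonyl. This gives 3,5-bis[4-(benzyloxy)benzyl]-6-(1-[4-(benzyloxy)phenyl]-5-{5-(benzyloxy)-2-[4-(benzyloxy)benzyl]phenyl}-3-hydroxypentan-2-yl)-4-methoxy-2H-pyran-2-one F4, a diastereomer mixture of no consequence.
- Dess–Martin oxidation (CH2Cl2, NaHCO3, 25 °C) gives 15.

**Step 3.** Proton transfer from the more acidic diketo ester to unreacted dianion, together with enolisation of ester 2, may stall the acylation of the secondary γ-carbanion.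

The fallback sets out from 2 and 3 and comes back at 4. The acyl donor is replaced by an aldehyde, so the primary adduct is an alkoxide that cannot quench the dianion.
- iBu2AlH (toluene, −78 °C) reduces 2 to 3-[4-(benzyloxy)phenyl]propanal F5.
- The dianion of 3 (LiN(iPr)2, 2.1 equiv, THF, −78 °C) adds to it. This gives methyl 2,4-bis[4-(benzyloxy)benzyl]-7-[4-(benzyloxy)phenyl]-5-hydroxy-3-oxoheptanoate F6.
- Dess–Martin oxidation gives 4.

Further compounds
F1 | step 11 | 3,5-bis[4-(benzyloxy)benzyl]-6-(1-[4-(benzyloxy)phenyl]-5-{5-(benzyloxy)-2-[4-(benzyloxy)benzyl]phenyl}-3-oxopentan-2-yl)-4-hydroxy-2H-pyran-2-one (racemic, labile centre) | O=C1OC(C(Cc2ccc(OCc3ccccc3)cc2)C(=O)CCc2cc(OCc3ccccc3)ccc2Cc2ccc(OCc3ccccc3)cc2)=C(Cc2ccc(OCc3ccccc3)cc2)C(O)=C1Cc1ccc(OCc2ccccc2)cc1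
F2 | step 11 | 2,4,6-tris[4-(benzyloxy)benzyl]-5-(2-{5-(benzyloxy)-2-[4-(benzyloxy)benzyl]phenyl}ethyl)benzene-1,3-diol | Oc1c(Cc2ccc(OCc3ccccc3)cc2)c(O)c(Cc2ccc(OCc3ccccc3)cc2)c(CCc2cc(OCc3ccccc3)ccc2Cc2ccc(OCc3ccccc3)cc2)c1Cc1ccc(OCc2ccccc2)cc1
F3 | step 10 | 3-{5-(benzyloxy)-2-[4-(benzyloxy)benzyl]phenyl}propanal | O=CCCc1cc(OCc2ccccc2)ccc1Cc1ccc(OCc2ccccc2)cc1
F4 | step 10 | 3,5-bis[4-(benzyloxy)benzyl]-6-(1-[4-(benzyloxy)phenyl]-5-{5-(benzyloxy)-2-[4-(benzyloxy)benzyl]phenyl}-3-hydroxypentan-2-yl)-4-methoxy-2H-pyran-2-one (diastereomer mixture) | COC1=C(Cc2ccc(OCc3ccccc3)cc2)C(=O)OC(C(Cc2ccc(OCc3ccccc3)cc2)C(O)CCc2cc(OCc3ccccc3)ccc2Cc2ccc(OCc3ccccc3)cc2)=C1Cc1ccc(OCc2ccccc2)cc1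
F5 | step 3 | 3-[4-(benzyloxy)phenyl]propanal | O=CCCc1ccc(OCc2ccccc2)cc1
F6 | step 3 | methyl 2,4-bis[4-(benzyloxy)benzyl]-7-[4-(benzyloxy)phenyl]-5-hydroxy-3-oxoheptanoate (diastereomer mixture) | COC(=O)C(Cc1ccc(OCc2ccccc2)cc1)C(=O)C(Cc1ccc(OCc2ccccc2)cc1)C(O)CCc1ccc(OCc2ccccc2)cc1
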